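**Retrosynthetic overview**
1. Enone C=C: Claisen–Schmidt condensation of an aryl methyl ketone with 4-hydroxybenzaldehyde (last step).
2. C2 stereocentre: enantioselective hydrogenation of the C2=C3 bond of a 2-substituted benzofuran.
3. Key C–C bond, C2–C(OH)Me2: a C2-lithiated benzofuran is an α-metalated enol ether, i.e. the acyl anion of the masked arylacetaldehyde carbonyl. It adds to acetone, joining two carbonyl-level (normally electrophilic) carbons, while the methyl ketone rides through as its enolate.
4. Furan ring: O-alkylation of paeonol with bromoacetaldehyde diethyl acetal, then acid cyclodehydration onto the only free ortho position.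
5. Ring order: benzene ring bought (paeonol) → furan ring (step 2) → reduced to the dihydrofuran ring (step 4); the hydroxyphenyl ring arrives with the aldehyde.

Assumption: the SMILES is read as the (2R),(E) isomer; the ligand antipode that gives 2R in step 4 is chosen by a test run.

**Step 1**
Reactants: 1 paeonol (1-(2-hydroxy-4-methoxyphenyl)ethan-1-one); 2 bromoacetaldehyde diethyl acetal (2-bromo-1,1-diethoxyethane)
Product: 3 1-[2-(2,2-diethoxyethoxy)-4-methoxyphenyl]ethan-1-one
Conditions: K2CO3, DMF, 120 °C
Reagents that add atoms: none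
Why: Williamson ether synthesis, in which the phenoxide of 1 displaces bromide from the primary halide 2 by SN2 and the acetal and ketone are inert to carbonate.

**Step 2**
Reactants: 3 1-[2-(2,2-diethoxyethoxy)-4-methoxyphenyl]ethan-1-one
Product: 5 1-(4-methoxy-1-benzofuran-7-yl)ethan-1-one, via 3-ethoxy-2,3-dihydrobenzofuran intermediate 4 (not isolated)
Conditions: Amberlyst-15, PhCl, reflux (EtOH distilled off)
Reagents that add atoms: none
Why: Acid-promoted intramolecular Friedel–Crafts cyclodehydration, in which the oxocarbenium ion from the acetal attacks the only free ortho position (flanked and activated by both oxygen substituents) and loss of the second ethanol aromatises the furan ring.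

**Step 3 (key step)**
Reactants: 5 1-(4-methoxy-1-benzofuran-7-yl)ethan-1-one; 6 acetone
Product: 8 1-[2-(2-hydroxypropan-2-yl)-4-methoxy-1-benzofuran-7-yl]ethan-1-one, via C2-lithiated lithium enolate 7 (not isolated)
Conditions: LiN(i-Pr)2 (2.3 equiv), THF, −78 °C, 1 h (5 added to the base); then 6 (1.5 equiv), −78 °C; AcOH, −78 °C → rt
Reagents that add atoms: none
Why: The first equivalent of amide base turns the acetyl group into its lithium enolate (self-protection) and the second removes the acidic C2–H (pKa about 33) to give an α-lithiated cyclic enol ether, an acyl-anion (d1) equivalent of the latent arylacetaldehyde carbonyl, whose 1,2-addition to acetone joins two carbonyl-level carbons in a reversed-polarity carbonyl addition; no stereocentre is formed.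

**Step 4**
Reactants: 8 1-[2-(2-hydroxypropan-2-yl)-4-methoxy-1-benzofuran-7-yl]ethan-1-one
Product: 9 1-[(2R)-2-(2-hydroxypropan-2-yl)-4-methoxy-2,3-dihydro-1-benzofuran-7-yl]ethan-1-one
Conditions: H2 (50 bar), [Ir(cod)(L*)][B(C6H3(CF3)2)4] (2 mol%), CH2Cl2, 40 °C (cod = cycloocta-1,5-diene; L* = 8-(di-tert-butylphosphanyloxy)-2-phenyl-5,6,7,8-tetrahydroquinoline, antipode giving 2R)
Reagents that add atoms: none
Why: Asymmetric hydrogenation of a 2-alkylbenzofuran with a cationic iridium pyridine–phosphinite catalyst, in which H2 is delivered to one enantioface of the planar C2=C3 enol-ether bond inside the chiral N,P pocket to set C2 as R, and aryl ketones are not reduced by this catalyst class.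

**Step 5**
Reactants: 9 1-[(2R)-2-(2-hydroxypropan-2-yl)-4-methoxy-2,3-dihydro-1-benzofuran-7-yl]ethan-1-one; 10 4-hydroxybenzaldehyde
Product: 12 (E)-1-[(2R)-2-(2-hydroxypropan-2-yl)-4-methoxy-2,3-dihydro-1-benzofuran-7-yl]-3-(4-hydroxyphenyl)prop-2-en-1-one, via β-hydroxy ketone aldol adduct 11 (not isolated)
Conditions: KOH (50% aq.), EtOH, rt, 24–48 h; then HCl (1 M) to pH 5
Reagents that add atoms: none
Why: Claisen–Schmidt condensation, in which the enolate of 9 adds to 10 and aldol 11 dehydrates by E1cB to the thermodynamically favoured E-enone, while C2 has no acidic hydrogen and keeps its R configuration.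

**Compound list**
1 | paeonol, 1-(2-hydroxy-4-methoxyphenyl)ethan-1-one | CC(=O)c1ccc(OC)cc1O | starting material
2 | bromoacetaldehyde diethyl acetal, 2-bromo-1,1-diethoxyethane | CCOC(CBr)OCC | starting material
3 | 1-[2-(2,2-diethoxyethoxy)-4-methoxyphenyl]ethan-1-one | CCOC(COc1cc(OC)ccc1C(C)=O)OCC | intermediate
4 | 1-(3-ethoxy-4-methoxy-2,3-dihydro-1-benzofuran-7-yl)ethan-1-one (racemic, not isolated) | CCOC1COc2c(C(C)=O)ccc(OC)c12 | intermediate
5 | 1-(4-methoxy-1-benzofuran-7-yl)ethan-1-one | COc1ccc(C(C)=O)c2occc12 | intermediate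
6 | acetone | CC(C)=O | starting material
7 | lithium 1-(2-lithio-4-methoxy-1-benzofuran-7-yl)ethen-1-olate (not isolated) | COc1ccc(C(=C)O[Li])c2oc([Li])cc12 | intermediate
8 | 1-[2-(2-hydroxypropan-2-yl)-4-methoxy-1-benzofuran-7-yl]ethan-1-one | COc1ccc(C(C)=O)c2oc(C(C)(C)O)cc12 | intermediate
9 | 1-[(2R)-2-(2-hydroxypropan-2-yl)-4-methoxy-2,3-dihydro-1-benzofuran-7-yl]ethan-1-one | COc1ccc(C(C)=O)c2c1C[C@H](C(C)(C)O)O2 | intermediate
10 | 4-hydroxybenzaldehyde | O=Cc1ccc(O)cc1 | starting material
11 | 3-hydroxy-1-[(2R)-2-(2-hydroxypropan-2-yl)-4-methoxy-2,3-dihydro-1-benzofuran-7-yl]-3-(4-hydroxyphenyl)propan-1-one (both carbinol epimers, not isolated) | COc1ccc(C(=O)CC(O)c3ccc(O)cc3)c2c1C[C@H](C(C)(C)O)O2 | intermediate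
12 | (E)-1-[(2R)-2-(2-hydroxypropan-2-yl)-4-methoxy-2,3-dihydro-1-benzofuran-7-yl]-3-(4-hydroxyphenyl)prop-2-en-1-one | COc1ccc(C(=O)/C=C/c2ccc(O)cc2)c2c1C[C@H](C(C)(C)O)O2 | target

**Step count**
Total steps: 5. Longest linear sequence: 5 (1 → 3 → 5 → 8 → 9 → 12).

**Three steps most likely to fail**

Step 4 (highest risk). The 2-substituent is a bulky tertiary carbinol, and acidic iridium hydrides could ionise this furfuryl-type alcohol, leading to the 2-isopropyl by-product or low ee. The fallback sets out from 8 and comes back at 9. Compound 8 is hydrogenated under base-conditioned, acid-free conditions with the ruthenium bis-carbene catalyst formed from [Ru(cod)(2-methylallyl)2], 1,3-bis[(S)-1-(naphthalen-1-yl)ethyl]imidazolinium tetrafluoroborate and KOtBu (hexane/toluene, H2 60 bar, 25 °C; carbene antipode chosen for 2R). This system reduces the furan ring enantioselectively but also the aryl ketone, giving 1-[(2R)-2-(2-hydroxypropan-2-yl)-4-methoxy-2,3-dihydro-1-benzofuran-7-yl]ethan-1-ol F1 as a mixture of carbinol epimers. The benzylic secondary alcohol of F1 is then re-oxidised with Pr4N[RuO4] (5 mol%) and N-methylmorpholine N-oxide in CH2Cl2 (Ley–Griffith oxidation), which leaves the tertiary alcohol untouched and returns 9.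

Step 3. The enolate may undergo aldol addition to acetone, or the second deprotonation may be incomplete. The fallback sets out from 5 and comes back at 8, keeping the same reversed-polarity bond formation but on a masked ketone. Compound 5 is ketalised (ethylene glycol, p-TsOH cat., toluene, Dean–Stark) to 4-methoxy-7-(2-methyl-1,3-dioxolan-2-yl)-1-benzofuran F2. F2 is lithiated at C2 with n-BuLi (1.1 equiv, THF, −78 °C), treated with acetone 6 and quenched with water to give 2-[4-methoxy-7-(2-methyl-1,3-dioxolan-2-yl)-1-benzofuran-2-yl]propan-2-ol F3. Mild hydrolysis (pyridinium p-toluenesulfonate, acetone/H2O, 40 °C) then frees the ketone to give 8.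

Step 2. The acetyl group can compete through intramolecular aldol-type closure, and the oxocarbenium ion can oligomerise. The fallback sets out from 1 and comes back at 5, building the furan ring by sigmatropic rearrangement and oxidative cleavage instead. Paeonol 1 is O-allylated (allyl bromide, K2CO3, acetone, reflux) to 1-[4-methoxy-2-(prop-2-en-1-yloxy)phenyl]ethan-1-one F4. Aromatic Claisen rearrangement (N,N-diethylaniline, 200 °C) moves the allyl group to the only free ortho position, giving 1-[2-hydroxy-4-methoxy-3-(prop-2-en-1-yl)phenyl]ethan-1-one F5. Lemieux–Johnson cleavage (K2OsO4·2H2O cat., NaIO4, 2,6-lutidine, dioxane/H2O) gives the arylacetaldehyde, which closes to the lactol 1-(2-hydroxy-4-methoxy-2,3-dihydro-1-benzofuran-7-yl)ethan-1-one F6. Dehydration (p-TsOH cat., toluene, 80 °C) gives 5.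

**Further compounds**
F1 | step 4 | 1-[(2R)-2-(2-hydroxypropan-2-yl)-4-methoxy-2,3-dihydro-1-benzofuran-7-yl]ethan-1-ol (carbinol epimers) | COc1ccc(C(C)O)c2c1C[C@H](C(C)(C)O)O2
F2 | step 3 | 4-methoxy-7-(2-methyl-1,3-dioxolan-2-yl)-1-benzofuran | COc1ccc(C3(C)OCCO3)c2occc12
F3 | step 3 | 2-[4-methoxy-7-(2-methyl-1,3-dioxolan-2-yl)-1-benzofuran-2-yl]propan-2-ol | COc1ccc(C3(C)OCCO3)c2oc(C(C)(C)O)cc12
F4 | step 2 | 1-[4-methoxy-2-(prop-2-en-1-yloxy)phenyl]ethan-1-one | COc1ccc(C(C)=O)c(OCC=C)c1
F5 | step 2 | 1-[2-hydroxy-4-methoxy-3-(prop-2-en-1-yl)phenyl]ethan-1-one | COc1ccc(C(C)=O)c(O)c1CC=C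
F6 | step 2 | 1-(2-hydroxy-4-methoxy-2,3-dihydro-1-benzofuran-7-yl)ethan-1-one (racemic lactol) | COc1ccc(C(C)=O)c2OC(O)Cc12
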